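The target is the [4+2] dimer of 18-hydroxylabda-8(17),12E,14-triene, so one decalin alkylzinc reagent serves both halves, joined around the cyclohexene by two Negishi couplings and a catalyst-controlled Diels–Alder reaction. Everything rests on ring A (C1–C5, C10): its quaternary C4, bearing β-CH3 and α-CH2OH between C3 and C5, is read as the product of a cycloheptene oxide to cyclohexanecarbaldehyde contraction. The precursor is a trans-fused bicyclo[5.4.0]undecene α-epoxide built from (R)-carvone, whose isopropenyl group supplies C4/C19 and whose ring becomes ring B. In one operation a Lewis acid shifts C3 from C18 to C4, contracting the seven-membered ring to ring A, fixing C4 and releasing C18 as the aldehyde.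

Key step: step 5

Remark: bicyclic compounds from 9 on carry labdane locants (ring A = C1–C5 + C10, ring B = C5–C10, C17 on C8, C18 = oxygenated carbon on C4, C19 = methyl on C4, C20 = methyl on C10); primed locants belong to the unit whose C12′=C13′ alkene is attached to the cyclohexene.
Assumption: the (R)-configured oxazaborolidinium catalyst of step 18 (and the (R)-auxiliary of its fallback) is taken to deliver the dienophile to the diene face that gives 12S,14′S; if the sense proves opposite, the enantiomeric controller is used.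
Remark: 3 is used as its C6 epimer mixture, because step 2 planarises that centre again.

Step 1
Reactants: 1 (R)-(−)-carvone
Product: 3 (5R,6S)-2,6-dimethyl-5-(prop-1-en-2-yl)cyclohex-2-en-1-one (trans-6-methylcarvone), via lithium enolate of carvone 2 (not isolated)
Conditions: LiN(i-Pr)2, THF, −78 °C; MeI, −78 → 0 °C
Reagents that add atoms: iodomethane CI
Why: Kinetic α′-deprotonation of the cross-conjugated enone and enolate C-alkylation should methylate C6 (the future C10); its configuration does not matter because step 2 re-forms the enolate.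

Step 2
Reactants: 3 trans-6-methylcarvone; 4 5-iodopent-1-ene
Product: 6 (5S,6S)-2,6-dimethyl-6-(pent-4-en-1-yl)-5-(prop-1-en-2-yl)cyclohex-2-en-1-one, via lithium enolate of 6-methylcarvone 5 (not isolated)
Conditions: LiN(i-Pr)2, THF, −78 °C; 4 (3 equiv.), DMPU, −78 °C → rt
Reagents that add atoms: none
Why: Enolate alkylation of the tetrasubstituted enolate should occur anti to the neighbouring isopropenyl group, which sets the quaternary centre (future C10) with methyl cis to isopropenyl, as the trans ring fusion requires.

Step 3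
Reactants: 6 dialkylated carvone
Product: 7 (4aS,9aS)-2,5,9a-trimethyl-4,4a,7,8,9,9a-hexahydro-1H-benzo[7]annulen-1-one
Conditions: second-generation Grubbs catalyst (H2IMes)(PCy3)Cl2Ru=CHPh (5 mol%), CH2Cl2, 40 °C
Reagents that add atoms: none
Why: Ring-closing metathesis between the isopropenyl and the terminal vinyl group should close the trans-fused cycloheptene with its trisubstituted C4=C18 alkene, the conjugated enone alkene being inert.

Step 4
Reactants: 7 bicyclic dienone
Product: 8 α-epoxide (5,6-epoxy-2,5,9a-trimethyl-4,4a,5,6,7,8,9,9a-octahydro-1H-benzo[7]annulen-1-one; oxygen cis to 4a-H and trans to the 9a-methyl group)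
Conditions: mCPBA, NaHCO3, CH2Cl2, 0 °C
Reagents that add atoms: mCPBA O=C(OO)c1cccc(Cl)c1
Why: Prilezhaev epoxidation should select the electron-rich trisubstituted alkene over the enone and attack the face opposite the axial angular methyl group, placing both C–O bonds on the α-face, which the key step transfers to C4.

Step 5
Reactants: 8 α-epoxide
Product: 9 9-oxo-11,12,13,14,15,16-hexanorlabd-7-en-18-al (4β-CH3, 4α-CHO, 5α-H, 10β-CH3)
Conditions: MeAl(OAr)2 (Ar = 4-bromo-2,6-di-tert-butylphenyl; 2 equiv., pre-formed from AlMe3 and 2 ArOH), CH2Cl2, −78 °C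
Reagents that add atoms: none
Why: The oxophilic aluminium phenoxide binds the oxirane oxygen, the tertiary C4–O bond ionises and the C18–C3 ring bond migrates to C4 on the face opposite the departing oxygen while C18 becomes the aldehyde carbon (Meinwald rearrangement in its ring-contracting form). The closest known reaction type is the Lewis acid-promoted conversion of 1-methylcycloalkene oxides into 1-methylcycloalkanecarbaldehydes with one ring atom fewer, for which bulky aluminium aryloxides favour alkyl over hydride migration. Ring A (C1–C5, C10) is not closed by a cyclisation: it arises by this suprafacial 1,2-alkyl shift, which turns the seven-membered ring C10–C1–C2–C3–C18–C4–C5 into the six-membered ring by expelling C18. The single new stereocentre, quaternary C4, is set stereospecifically by the epoxide configuration from step 4: C3 enters anti to the α-oxygen, so the formyl group (C18) ends on the α-face and the C19 methyl on the β-face. The step needs ring-bond migration in preference to the C18 hydride shift (which would give the cycloheptanone) and no interference from the enone; the bulk of the aluminium reagent, the relief of seven-ring strain and the low temperature should secure the first, and the poor Lewis basicity of the hindered conjugated ketone the second.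

Step 6
Reactants: 9 keto aldehyde
Product: 10 18-hydroxy-11,12,13,14,15,16-hexanorlabd-7-en-9-one
Conditions: NaBH4, MeOH/CH2Cl2, −78 → −40 °C
Reagents that add atoms: none
Why: Chemoselective hydride reduction should take the aldehyde and leave the conjugated ketone, which is flanked by the quaternary C10 and far less electrophilic.

Step 7
Reactants: 10 hydroxy enone
Product: 11 18-(tert-butyldimethylsilyloxy)-11,12,13,14,15,16-hexanorlabd-7-en-9-one
Conditions: TBSCl, imidazole, DMF, rt
Reagents that add atoms: tert-butyldimethylsilyl chloride CC(C)(C)[Si](C)(C)Cl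
Why: Standard silylation of the primary neopentyl alcohol gives an ether that should survive the basic, reductive and organometallic steps up to the final deprotection.

Step 8
Reactants: 11 silyl ether enone
Product: 13 18-(tert-butyldimethylsilyloxy)-11,12,13,14,15,16-hexanorlabd-8-en-9-yl trifluoromethanesulfonate, via lithium 8-en-9-olate 12 (not isolated)
Conditions: LiBH(s-Bu)3, THF, −78 °C; PhNTf2, −78 → 0 °C
Reagents that add atoms: N-phenylbis(trifluoromethanesulfonimide) O=S(=O)(N(c1ccccc1)S(=O)(=O)C(F)(F)F)C(F)(F)F
Why: Conjugate (1,4) hydride reduction of the hindered enone gives the tetrasubstituted enolate regiospecifically, and O-triflation traps it as the C9 enol triflate.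

Step 9
Reactants: 13 enol triflate
Product: 14 methyl 18-(tert-butyldimethylsilyloxy)-12,13,14,15,16-pentanorlabd-8-en-11-oate
Conditions: Pd(OAc)2 (cat.), PPh3, CO (1 atm), MeOH, Et3N, DMF, 60 °C
Reagents that add atoms: carbon monoxide [C-]#[O+]; methanol CO
Why: Palladium-catalysed methoxycarbonylation of the enol triflate installs C11 at the ester oxidation level on C9.

Step 10
Reactants: 14 conjugated ester
Product: 16 methyl 18-(tert-butyldimethylsilyloxy)-12,13,14,15,16-pentanorlabd-8(17)-en-11-oate (9α-H), via exocyclic lithium dienolate 15 (not isolated)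
Conditions: LiN(i-Pr)2, THF–DMPU, −78 °C; AcOH, −78 °C
Reagents that add atoms: none
Why: Deconjugative protonation: γ-deprotonation of the C17 methyl, which lies cis to the ester, gives the exocyclic dienolate, and kinetic α-protonation at C9 from the α-face (anti to the axial C20 methyl) should give the 8(17)-ene with the C9 substituent β.

Step 11
Reactants: 16 β,γ-unsaturated ester
Product: 17 18-(tert-butyldimethylsilyloxy)-12,13,14,15,16-pentanorlabd-8(17)-en-11-ol
Conditions: LiAlH4, Et2O, 0 °C
Reagents that add atoms: none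
Why: Hydride reduction of the ester gives the primary C11 alcohol without touching the silyl ether or the alkene.

Step 12
Reactants: 17 C11 alcohol
Product: 18 11-iodo-18-(tert-butyldimethylsilyloxy)-12,13,14,15,16-pentanorlabd-8(17)-ene
Conditions: I2, PPh3, imidazole, CH2Cl2, 0 °C → rt
Reagents that add atoms: iodine II
Why: Appel-type iodination converts the primary alcohol into the iodide from which the zinc reagent for both halves of the target is made.

Step 13
Reactants: 19 propargyl alcohol
Product: 21 (E)-3-iodo-2-methylprop-2-en-1-ol, via alkenylalane of propargyl alcohol 20 (not isolated)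
Conditions: AlMe3 (3 equiv.), Cp2ZrCl2 (0.25 equiv.), CH2Cl2, 0 °C → rt; I2, THF, −30 °C
Reagents that add atoms: trimethylaluminium C[Al](C)C; iodine II
Why: Zirconium-catalysed syn-carboalumination puts methyl on the internal and aluminium on the terminal alkyne carbon, and iodinolysis with retention gives the (E)-iodoalkene.

Step 14
Reactants: 21 iodo allylic alcohol
Product: 22 (E)-3-iodo-2-methylprop-2-enal
Conditions: MnO2, CH2Cl2, rt
Reagents that add atoms: none
Why: Allylic oxidation with MnO2 gives the enal without isomerising the alkene.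

Step 15
Reactants: 22 iodo enal
Product: 23 (E)-1-iodo-2-methylbuta-1,3-diene
Conditions: Ph3PCH3Br, NaN(SiMe3)2, THF, 0 °C; 22, −78 → 0 °C (product kept as a solution)
Reagents that add atoms: methyltriphenylphosphonium bromide C[P+](c1ccccc1)(c1ccccc1)c1ccccc1.[Br-]
Why: Wittig methylenation of the aldehyde completes the iododiene with the trisubstituted alkene geometry untouched.

Step 16
Reactants: 18 decalin iodide
Product: 24 [18-(tert-butyldimethylsilyloxy)-12,13,14,15,16-pentanorlabd-8(17)-en-11-yl]zinc iodide (LiCl complex; decanted from excess zinc, titrated with iodine and kept under argon as a THF stock solution that is divided between steps 17 and 21)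
Conditions: Zn dust (excess), LiCl, THF, 50 °C
Reagents that add atoms: zinc [Zn]
Why: LiCl-promoted direct insertion of zinc into the primary C–I bond gives the alkylzinc iodide without touching C9, the exocyclic alkene or the silyl ether; such solutions are storable, so one batch supplies both Negishi couplings.

Step 17
Reactants: 24 alkylzinc iodide (first portion of the stock solution); 23 iododiene
Product: 25 18-(tert-butyldimethylsilyloxy)labda-8(17),12E,14-triene
Conditions: Pd(OAc)2 (cat.), SPhos (cat.), THF, rt
Reagents that add atoms: none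
Why: Negishi coupling of the primary alkylzinc reagent with the (E)-alkenyl iodide should form C11–C12 with retention of alkene geometry and avoids an SN2 displacement at the β-branched C11.

Step 18
Reactants: 25 silylated triene; 26 methyl vinyl ketone
Product: 27 1-[(1S,2S)-3-methyl-2-{[18-(tert-butyldimethylsilyloxy)-12,13,14,15,16-pentanorlabd-8(17)-en-11-yl]}cyclohex-3-en-1-yl]ethan-1-one
Conditions: (R)-oxazaborolidinium triflimide [(R)-3,3-diphenyl-1-(2-methylphenyl)tetrahydro-1H,3H-pyrrolo[1,2-c][1,3,2]oxazaborole + HNTf2, oxazaborolidine in slight excess] (20 mol%), CH2Cl2, −78 → −40 °C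
Reagents that add atoms: none
Why: Lewis acid-catalysed asymmetric Diels–Alder reaction in which the terminal C12 alkyl substituent of the diene outweighs the C13 methyl and directs "ortho" bonding (C12–C14′ and C15–C15′), the endo transition state places the acetyl group cis to the C12 substituent, and the chiral cation selects the diene face, so that C12 and C14′ are set independently of the remote decalin.

Step 19
Reactants: 27 methyl ketone
Product: 30 (1S,2S)-1-ethynyl-3-methyl-2-{[18-(tert-butyldimethylsilyloxy)-12,13,14,15,16-pentanorlabd-8(17)-en-11-yl]}cyclohex-3-ene, via kinetic lithium enolate 28 (not isolated), via enol diethyl phosphate 29 (not isolated)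
Conditions: LiN(i-Pr)2 (1.1 equiv.), THF, −78 °C; ClP(O)(OEt)2, −78 °C → rt; LiN(i-Pr)2 (2.3 equiv.), −78 °C → rt
Reagents that add atoms: none
Why: Kinetic enolisation at the methyl group, O-phosphorylation and base-induced elimination of the enol phosphate convert the methyl ketone into the terminal alkyne without deprotonating the C14′ stereocentre.

Step 20
Reactants: 30 terminal alkyne
Product: 32 (1S,2S)-1-[(E)-1-iodoprop-1-en-2-yl]-3-methyl-2-{[18-(tert-butyldimethylsilyloxy)-12,13,14,15,16-pentanorlabd-8(17)-en-11-yl]}cyclohex-3-ene, via alkenyldimethylalane 31 (not isolated)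
Conditions: AlMe3 (3 equiv.), Cp2ZrCl2 (0.3 equiv.), CH2Cl2, 0 °C → rt; I2, THF, −30 °C
Reagents that add atoms: trimethylaluminium C[Al](C)C; iodine II
Why: Zirconium-catalysed syn-carboalumination of the terminal alkyne and iodinolysis with retention install the C16′ methyl and give the (E)-alkenyl iodide that fixes the 12′E geometry.

Step 21
Reactants: 24 alkylzinc iodide (second portion of the stock solution); 32 alkenyl iodide
Product: 33 18,18′-bis(tert-butyldimethylsilyl) ether of the target
Conditions: Pd(OAc)2 (cat.), SPhos (cat.), THF, rt → 40 °C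
Reagents that add atoms: none
Why: A second Negishi coupling joins C11′ of the alkylzinc reagent to C12′ of the alkenyl iodide with retention, completing the C40 skeleton.

Step 22
Reactants: 33 bis-silyl ether
Product: 34 target diol
Conditions: Bu4NF, THF, rt → 50 °C
Reagents that add atoms: none
Why: Fluoride-induced desilylation frees both neopentyl primary alcohols under conditions that leave the four alkenes and all stereocentres untouched.

Compound list
1 | (R)-(−)-carvone, (5R)-2-methyl-5-(prop-1-en-2-yl)cyclohex-2-en-1-one | CC1=CC[C@H](CC1=O)C(C)=C | starting material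
2 | lithium enolate of carvone (kinetic, cross-conjugated) | [Li]OC1=C[C@H](C(C)=C)CC=C1C | intermediate
3 | (5R,6S)-2,6-dimethyl-5-(prop-1-en-2-yl)cyclohex-2-en-1-one (trans-6-methylcarvone, major epimer drawn) | CC1=CC[C@@H](C(C)=C)[C@H](C)C1=O | intermediate
4 | 5-iodopent-1-ene | C=CCCCI | starting material
5 | lithium enolate of 6-methylcarvone | [Li]OC1=C(C)[C@H](C(C)=C)CC=C1C | intermediate
6 | (5S,6S)-2,6-dimethyl-6-(pent-4-en-1-yl)-5-(prop-1-en-2-yl)cyclohex-2-en-1-one | CC1=CC[C@@H](C(C)=C)[C@](C)(CCCC=C)C1=O | intermediate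
7 | (4aS,9aS)-2,5,9a-trimethyl-4,4a,7,8,9,9a-hexahydro-1H-benzo[7]annulen-1-one | CC1=CC[C@H]2C(C)=CCCC[C@]2(C)C1=O | intermediate
8 | 5,6-α-epoxide of 7 (oxygen cis to 4a-H, trans to 9a-CH3) | CC1=CC[C@H]2[C@]3(C)O[C@@H]3CCC[C@]2(C)C1=O | intermediate
9 | 9-oxo-11,12,13,14,15,16-hexanorlabd-7-en-18-al (4β-CH3, 4α-CHO) | CC1=CC[C@H]2[C@](C)(C=O)CCC[C@]2(C)C1=O | intermediate
10 | 18-hydroxy-11,12,13,14,15,16-hexanorlabd-7-en-9-one | CC1=CC[C@H]2[C@](C)(CO)CCC[C@]2(C)C1=O | intermediate
11 | 18-(tert-butyldimethylsilyloxy)-11,12,13,14,15,16-hexanorlabd-7-en-9-one | CC1=CC[C@H]2[C@](C)(CO[Si](C)(C)C(C)(C)C)CCC[C@]2(C)C1=O | intermediate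
12 | lithium 18-(tert-butyldimethylsilyloxy)-11,12,13,14,15,16-hexanorlabd-8-en-9-olate | CC1=C(O[Li])[C@@]2(C)CCC[C@@](C)(CO[Si](C)(C)C(C)(C)C)[C@@H]2CC1 | intermediate
13 | 18-(tert-butyldimethylsilyloxy)-11,12,13,14,15,16-hexanorlabd-8-en-9-yl trifluoromethanesulfonate | CC1=C(OS(=O)(=O)C(F)(F)F)[C@@]2(C)CCC[C@@](C)(CO[Si](C)(C)C(C)(C)C)[C@@H]2CC1 | intermediate
14 | methyl 18-(tert-butyldimethylsilyloxy)-12,13,14,15,16-pentanorlabd-8-en-11-oate | CC1=C(C(=O)OC)[C@@]2(C)CCC[C@@](C)(CO[Si](C)(C)C(C)(C)C)[C@@H]2CC1 | intermediate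
15 | exocyclic lithium dienolate of 14 (8(17),9(11)-diene) | C=C1CC[C@H]2[C@](C)(CO[Si](C)(C)C(C)(C)C)CCC[C@]2(C)C1=C(OC)O[Li] | intermediate
16 | methyl 18-(tert-butyldimethylsilyloxy)-12,13,14,15,16-pentanorlabd-8(17)-en-11-oate (9α-H) | C=C1CC[C@H]2[C@](C)(CO[Si](C)(C)C(C)(C)C)CCC[C@]2(C)[C@H]1C(=O)OC | intermediate
17 | 18-(tert-butyldimethylsilyloxy)-12,13,14,15,16-pentanorlabd-8(17)-en-11-ol | C=C1CC[C@H]2[C@](C)(CO[Si](C)(C)C(C)(C)C)CCC[C@]2(C)[C@H]1CO | intermediate
18 | 11-iodo-18-(tert-butyldimethylsilyloxy)-12,13,14,15,16-pentanorlabd-8(17)-ene | C=C1CC[C@H]2[C@](C)(CO[Si](C)(C)C(C)(C)C)CCC[C@]2(C)[C@H]1CI | intermediate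
19 | propargyl alcohol (prop-2-yn-1-ol) | C#CCO | starting material
20 | (E)-alkenyldimethylalane of propargyl alcohol (O-aluminated) | C[Al](C)/C=C(\C)CO[Al](C)C | intermediate
21 | (E)-3-iodo-2-methylprop-2-en-1-ol | I/C=C(\C)CO | intermediate
22 | (E)-3-iodo-2-methylprop-2-enal | I/C=C(\C)C=O | intermediate
23 | (E)-1-iodo-2-methylbuta-1,3-diene | I/C=C(\C)C=C | intermediate
24 | [18-(tert-butyldimethylsilyloxy)-12,13,14,15,16-pentanorlabd-8(17)-en-11-yl]zinc iodide (THF stock solution, LiCl complex) | C=C1CC[C@H]2[C@](C)(CO[Si](C)(C)C(C)(C)C)CCC[C@]2(C)[C@H]1C[Zn]I | intermediate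
25 | 18-(tert-butyldimethylsilyloxy)labda-8(17),12E,14-triene | C=C1CC[C@H]2[C@](C)(CO[Si](C)(C)C(C)(C)C)CCC[C@]2(C)[C@H]1C/C=C(\C)C=C | intermediate
26 | methyl vinyl ketone (but-3-en-2-one) | CC(=O)C=C | starting material
27 | 1-[(1S,2S)-3-methyl-2-{[18-(tert-butyldimethylsilyloxy)-12,13,14,15,16-pentanorlabd-8(17)-en-11-yl]}cyclohex-3-en-1-yl]ethan-1-one (cis) | CC(=O)[C@H]1CCC=C(C)[C@H]1C[C@H]1C(=C)CC[C@H]2[C@](C)(CO[Si](C)(C)C(C)(C)C)CCC[C@]12C | intermediate
28 | kinetic lithium enolate of 27 (methyl side) | C=C(O[Li])[C@H]1CCC=C(C)[C@H]1C[C@H]1C(=C)CC[C@H]2[C@](C)(CO[Si](C)(C)C(C)(C)C)CCC[C@]12C | intermediate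
29 | enol diethyl phosphate of 27 | C=C(OP(=O)(OCC)OCC)[C@H]1CCC=C(C)[C@H]1C[C@H]1C(=C)CC[C@H]2[C@](C)(CO[Si](C)(C)C(C)(C)C)CCC[C@]12C | intermediate
30 | (1S,2S)-1-ethynyl-3-methyl-2-{[18-(tert-butyldimethylsilyloxy)-12,13,14,15,16-pentanorlabd-8(17)-en-11-yl]}cyclohex-3-ene | C#C[C@H]1CCC=C(C)[C@H]1C[C@H]1C(=C)CC[C@H]2[C@](C)(CO[Si](C)(C)C(C)(C)C)CCC[C@]12C | intermediate
31 | (E)-alkenyldimethylalane from 30 | C[Al](C)/C=C(\C)[C@H]1CCC=C(C)[C@H]1C[C@H]1C(=C)CC[C@H]2[C@](C)(CO[Si](C)(C)C(C)(C)C)CCC[C@]12C | intermediate
32 | (1S,2S)-1-[(E)-1-iodoprop-1-en-2-yl]-3-methyl-2-{[18-(tert-butyldimethylsilyloxy)-12,13,14,15,16-pentanorlabd-8(17)-en-11-yl]}cyclohex-3-ene | I/C=C(\C)[C@H]1CCC=C(C)[C@H]1C[C@H]1C(=C)CC[C@H]2[C@](C)(CO[Si](C)(C)C(C)(C)C)CCC[C@]12C | intermediate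
33 | 18,18′-bis(tert-butyldimethylsilyl) ether of the target | C=C1CC[C@H]2[C@](C)(CO[Si](C)(C)C(C)(C)C)CCC[C@]2(C)[C@H]1C/C=C(\C)[C@H]1CCC=C(C)[C@H]1C[C@H]1C(=C)CC[C@H]2[C@](C)(CO[Si](C)(C)C(C)(C)C)CCC[C@]12C | intermediate
34 | target diol: [4+2] dimer of 18-hydroxylabda-8(17),12E,14-triene (cyclohexene C12–C13=C14–C15–C15′–C14′; C12–C14′ and C15–C15′ bonds; 12S,14′S, cis; 12′E) | C=C1CC[C@H]2[C@](C)(CO)CCC[C@]2(C)[C@H]1C/C=C(\C)[C@H]1CCC=C(C)[C@H]1C[C@H]1C(=C)CC[C@H]2[C@](C)(CO)CCC[C@]12C | target

Total step count: 22. Longest linear sequence: 19 steps (steps 1–12 and 16–22); steps 13–15 form a three-step side branch, and the zinc reagent 24 from step 16 enters the route twice (steps 17 and 21).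

Steps most likely to fail

Step 18. The catalyst may fail to impose one diene face and the endo mode on a diene whose own stereocentres are remote, or the strongly Lewis-acidic medium may isomerise the exocyclic alkene. The fallback sets out from 25 and returns at 27, and hands the control to a covalently bound auxiliary. Compound 25 and (R)-3-acryloyl-4-benzyl-1,3-oxazolidin-2-one with Et2AlCl in CH2Cl2 at −78 °C should give, through the chelated s-cis dienophile, the cis-imide F5. AlMe3 with MeNH(OMe)·HCl then gives the Weinreb amide F6, and MeMgBr in THF delivers ketone 27.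

Step 5. The 1,2-hydride shift from C18 may outrun migration of the ring bond, or a long-lived C4 cation may loosen the stereochemical link to the epoxide. The fallback sets out from 8 and returns at 10, and moves the contraction from the cationic to the anionic manifold. Under conditions that favour the hydride shift (a small Lewis acid such as BF3·OEt2 in benzene), 8 gives the cycloheptanone F1. SO2Cl2 chlorinates its more substituted α-carbon C4 on the face opposite the angular methyl, giving the chloroketone F2. NaOMe in Et2O induces a Favorskii rearrangement through the cyclopropanone (C3 displaces chloride with inversion, and the ring opens toward the less substituted carbanion) to the methyl ester F3. LiAlH4 reduces the ester and the enone carbonyl to the diol F4, and MnO2 re-oxidises the allylic alcohol to give 10.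

Step 10. Deprotonation may occur at ring carbon C7 instead of C17, or the dienolate may be protonated at C17 or from the β-face of C9. The fallback sets out from 14 and returns at 16, and replaces the base-mediated process by a photochemical deconjugation (hν 254 nm, hexane, catalytic 1,2-dimethylimidazole). Photoenolisation by 1,5-hydrogen transfer can only take a hydrogen from the C17 methyl, the γ-position cis to the ester carbonyl, and ketonisation of the dienol at C9 gives 16, so no new compound arises (F0).

Further compounds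
F1 | step 5 | cycloheptanone from hydride shift: (4aS,9aS)-2,5,9a-trimethyl-4a,5,7,8,9,9a-hexahydro-1H-benzo[7]annulene-1,6(4H)-dione (C5 epimers) | CC1=CC[C@H]2C(C)C(=O)CCC[C@]2(C)C1=O
F2 | step 5 | 5-chloro derivative of F1 (chlorine α, trans to the angular methyl) | CC1=CC[C@H]2[C@](C)(Cl)C(=O)CCC[C@]2(C)C1=O
F3 | step 5 | methyl 9-oxo-11,12,13,14,15,16-hexanorlabd-7-en-18-oate | CC1=CC[C@H]2[C@](C)(C(=O)OC)CCC[C@]2(C)C1=O
F4 | step 5 | 11,12,13,14,15,16-hexanorlabd-7-ene-9,18-diol (C9 epimers) | CC1=CC[C@H]2[C@](C)(CO)CCC[C@]2(C)C1O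
F5 | step 18 | (R)-4-benzyl-3-{(1S,2S)-3-methyl-2-{[18-(tert-butyldimethylsilyloxy)-12,13,14,15,16-pentanorlabd-8(17)-en-11-yl]}cyclohex-3-ene-1-carbonyl}-1,3-oxazolidin-2-one | O=C(N1C(=O)OC[C@H]1Cc1ccccc1)[C@H]1CCC=C(C)[C@H]1C[C@H]1C(=C)CC[C@H]2[C@](C)(CO[Si](C)(C)C(C)(C)C)CCC[C@]12C
F6 | step 18 | (1S,2S)-N-methoxy-N,3-dimethyl-2-{[18-(tert-butyldimethylsilyloxy)-12,13,14,15,16-pentanorlabd-8(17)-en-11-yl]}cyclohex-3-ene-1-carboxamide | CON(C)C(=O)[C@H]1CCC=C(C)[C@H]1C[C@H]1C(=C)CC[C@H]2[C@](C)(CO[Si](C)(C)C(C)(C)C)CCC[C@]12C
F0 | step 10 | none | none
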